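**Retrosynthetic overview**

1. The strategy rests on C12, the carbinol carbon of the cyclopentenone ring (C8–C9–C10–C11–C12). It carries two CH2 arms, ring carbon C8 leading to the C9 carbonyl and chain carbon C13 leading to C14, and it also carries the C11=C10(Cl) unit. C8–C9 and C13–C14 are therefore both formylmethyl groups on a carbinol carbon that also bears a chloroethynyl group (C11≡C10–Cl).
2. Late stage: the C12 hydroxyl is freed last. C6–C7 comes from a Stille coupling of a (7Z)-enol triflate (C7 from a formate, geometry from a sodium chelate) with a (5Z)-alkenylstannane. C14=C15 comes from a Z-selective Wittig reaction.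
3. Key disconnection: C9–C10, by enantiotopic-group-selective rhodium-catalysed alkyne hydroacylation of an achiral dialdehyde. It closes the cyclopentenone, places chlorine on C10 and sets C12.
4. The dialdehyde comes from ethyl 3-(trimethylsilyl)prop-2-ynoate by double allylation, O-silylation, C-desilylation, chlorination and double ozonolysis.
5. Ring order: the cyclopentenone is the only ring and is formed in step 6.

Key step: step 6

Remark on numbering: positions in the target are given in prostanoid numbering (C1 ester carbon, C12 carbinol carbon, C20 chain-end methyl).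

Assumption: the sense in which (R)-Tol-BINAP selects between the two formyl arms cannot be derived from the known diyne cases, where the ligand chooses between alkynes. The (R) ligand is written, and its antipode is taken if the first run gives the (1R) product.

**Route**

Step 1
Reactants: 1 ethyl 3-(trimethylsilyl)prop-2-ynoate; 2 allylmagnesium bromide
Product: 4 4-[(trimethylsilyl)ethynyl]hepta-1,6-dien-4-ol, via allyl ynone 3 (not isolated)
Conditions: 2 (2.3 equiv), THF/Et2O, −78 to 0 °C; then H2O (aq. NH4Cl work-up)
Reagents that add atoms: none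
Why: Double Grignard addition to an ester: the allyl reagent attacks the carbonyl 1,2 through a cyclic transition state while the silyl group shields the β-carbon, and ynone 3 is more electrophilic than ester 1, so the symmetric tertiary carbinol without a stereocentre should form.

Step 2
Reactants: 4 4-[(trimethylsilyl)ethynyl]hepta-1,6-dien-4-ol
Product: 5 triethyl({4-[(trimethylsilyl)ethynyl]hepta-1,6-dien-4-yl}oxy)silane
Conditions: Et3SiOTf, 2,6-lutidine, CH2Cl2, −78 to 0 °C
Reagents that add atoms: triethylsilyl trifluoromethanesulfonate, CC[Si](CC)(CC)OS(=O)(=O)C(F)(F)F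
Why: Silylation of a hindered tertiary alcohol with a silyl triflate and a non-nucleophilic pyridine base is reliable, and the triethylsilyl ether should last through the bases, ozone and palladium still to come yet leave with fluoride at the end.

Step 3
Reactants: 5 triethyl({4-[(trimethylsilyl)ethynyl]hepta-1,6-dien-4-yl}oxy)silane
Product: 6 triethyl[(4-ethynylhepta-1,6-dien-4-yl)oxy]silane
Conditions: K2CO3, MeOH, rt
Reagents that add atoms: none
Why: Base-catalysed methanolysis (protodesilylation of an alkynylsilane) cleaves the C(sp)–Si bond much faster than the hindered tertiary O–SiEt3 bond.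

Step 4
Reactants: 6 triethyl[(4-ethynylhepta-1,6-dien-4-yl)oxy]silane
Product: 8 {[4-(chloroethynyl)hepta-1,6-dien-4-yl]oxy}triethylsilane, via lithium acetylide 7 (not isolated)
Conditions: n-BuLi, THF, −78 °C; then N-chlorosuccinimide, −78 °C to rt
Reagents that add atoms: N-chlorosuccinimide, O=C1CCC(=O)N1Cl
Why: Deprotonation of the terminal alkyne and electrophilic chlorination of the lithium acetylide is a standard way to 1-chloroalkynes, and neither the allyl groups nor the silyl ether should be touched at −78 °C.

Step 5
Reactants: 8 {[4-(chloroethynyl)hepta-1,6-dien-4-yl]oxy}triethylsilane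
Product: 10 3-(chloroethynyl)-3-(triethylsilyloxy)pentanedial, via bis-ozonide 9 (not isolated)
Conditions: O3, CH2Cl2, −78 °C (Sudan Red 7B as end-point dye); then PPh3, −78 to 0 °C; used crude
Reagents that add atoms: ozone, [O-][O+]=O
Why: Ozonolysis with reductive work-up: ozone attacks the two electron-rich terminal alkenes far faster than the electron-poor chloroalkyne, and the neutral phosphine work-up avoids β-elimination of the silyloxy group from the dialdehyde, which has no stereocentre because both arms are the same.

Step 6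
Reactants: 10 3-(chloroethynyl)-3-(triethylsilyloxy)pentanedial
Product: 11 2-[(1S)-3-chloro-4-oxo-1-(triethylsilyloxy)cyclopent-2-en-1-yl]acetaldehyde
Conditions: [Rh(nbd)2]BF4 (10 mol%), (R)-Tol-BINAP (10 mol%), H2 then Ar (removal of nbd); CH2Cl2, rt, slow addition of 10
Reagents that add atoms: none
Why: Proposed new method: cationic monovalent rhodium carrying (R)-Tol-BINAP should insert into the C–H bond of one formyl group to give an acyl hydride of trivalent rhodium, deliver the hydride to C11 anti to the metal (trans hydrometalation of the tethered chloroalkyne) to form a six-membered acyl alkenyl rhodacycle with rhodium on C10, and release the enone by C9–C10 reductive elimination. The closest known reaction type is the cationic rhodium bisphosphine trans-hydroacylation of 4-alkynals to cyclopent-2-enones, which has also been run as a Tol-BINAP-controlled desymmetrisation of 3-alkoxy-1,4-diynes bearing one formylmethyl arm; not yet shown are the choice between two formyl arms on one alkyne and a chlorine on the alkyne terminus. The cyclopentenone ring (C8–C9–C10–C11–C12) closes in a formal 5-endo-dig mode, which is open here because the ring bond comes from reductive elimination at the metal and not from direct attack on the alkyne. C12 becomes the only stereocentre, and its configuration is set by the chiral bisphosphine, which has to take the formylmethyl arm that becomes C8–C9 and leave the one that stays as C13–C14. The step needs enantiotopic-group selectivity, C–H over C–Cl activation and a single cyclisation: the C12 silyloxy group next to both arms gives the ligand a fixed element to read as the 3-alkoxy group does in the known cases, the strong C(sp)–Cl bond and the chelate of formyl group and alkyne favour C–H insertion, and after the only alkyne is used up the remaining formyl group faces just a trisubstituted chloroalkene, a poor hydroacylation acceptor. The two-atom tether C8–C12 fixes the regiochemistry, so the acyl carbon C9 can only bond to C10 and chlorine ends on the α-carbon of the enone.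

Step 7
Reactants: 11 2-[(1S)-3-chloro-4-oxo-1-(triethylsilyloxy)cyclopent-2-en-1-yl]acetaldehyde; 12 hexyltriphenylphosphonium bromide
Product: 14 (4S)-2-chloro-4-[(2Z)-oct-2-en-1-yl]-4-(triethylsilyloxy)cyclopent-2-en-1-one, via phosphorus ylide 13 (not isolated)
Conditions: 12 (slight excess over base), NaN(SiMe3)2, THF, 0 °C; then 11, −78 to −20 °C
Reagents that add atoms: none
Why: Wittig olefination with a non-stabilised ylide under lithium-free conditions closes the cis-oxaphosphetane under kinetic control and so should give the 14Z alkene, and at −78 °C the aldehyde should react well before the hindered ketone or its α-protons; C12 is not involved.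

Step 8
Reactants: 14 (4S)-2-chloro-4-[(2Z)-oct-2-en-1-yl]-4-(triethylsilyloxy)cyclopent-2-en-1-one
Product: 17 (4R,5Z)-2-chloro-5-(hydroxymethylidene)-4-[(2Z)-oct-2-en-1-yl]-4-(triethylsilyloxy)cyclopent-2-en-1-one, via lithium dienolate 15 (not isolated), via lithium chelate 16 (not isolated)
Conditions: LiN(SiMe3)2 (1.1 equiv), THF, −78 °C; then HCO2CH2CF3, −78 °C; AcOH quench
Reagents that add atoms: 2,2,2-trifluoroethyl formate, O=COCC(F)(F)F
Why: Crossed Claisen condensation (formylation) of the kinetic lithium enolate: C8 is the only α-carbon bearing hydrogen, α'-enolates of 4-silyloxycyclopent-2-enones are known to survive at −78 °C without β-elimination, and the activated formate transfers the formyl group at that temperature to give, after the acetic acid quench and removal of trifluoroethanol and hexamethyldisilazane on isolation, the hydrogen-bonded Z-enol (the C12 descriptor changes to R only through priorities).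

Step 9
Reactants: 17 (4R,5Z)-2-chloro-5-(hydroxymethylidene)-4-[(2Z)-oct-2-en-1-yl]-4-(triethylsilyloxy)cyclopent-2-en-1-one
Product: 19 (Z)-{(5R)-3-chloro-5-[(2Z)-oct-2-en-1-yl]-2-oxo-5-(triethylsilyloxy)cyclopent-3-en-1-ylidene}methyl trifluoromethanesulfonate, via sodium chelate 18 (not isolated)
Conditions: NaH (1.05 equiv), Et2O, 0 °C; then Tf2O, −78 °C; used at once, dark
Reagents that add atoms: trifluoromethanesulfonic anhydride, O=S(=O)(OS(=O)(=O)C(F)(F)F)C(F)(F)F
Why: Enol triflate formation by O-sulfonylation of a sodium enolate: irreversible deprotonation of the acidic enol with NaH leaves only hydrogen and so no amine or alcohol that could consume Tf2O, the sodium ion held between the C9 carbonyl oxygen and the enolate oxygen in the weakly coordinating ether fixes the C7–O bond cis to C9 (hence 7Z), and the less hindered, formyl-derived oxygen is the one expected to be sulfonylated.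

Step 10
Reactants: 20 methyl hex-5-ynoate
Product: 21 methyl 6-iodohex-5-ynoate
Conditions: N-iodosuccinimide, AgNO3 (10 mol%), acetone, rt, dark
Reagents that add atoms: N-iodosuccinimide, O=C1CCC(=O)N1I
Why: Silver-catalysed electrophilic iodination of a terminal alkyne with N-iodosuccinimide is general and leaves the ester alone.

Step 11
Reactants: 21 methyl 6-iodohex-5-ynoate
Product: 22 methyl (5Z)-6-iodohex-5-enoate
Conditions: 2-nitrobenzenesulfonyl hydrazide, Et3N, THF/i-PrOH, rt
Reagents that add atoms: none
Why: Diimide reduction delivers both hydrogens to the same face of the triple bond in a concerted step, so the 1-iodoalkyne should give the Z-iodoalkene (the later 5Z geometry) without loss of iodine.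

Step 12
Reactants: 22 methyl (5Z)-6-iodohex-5-enoate
Product: 23 methyl (5Z)-6-(trimethylstannyl)hex-5-enoate
Conditions: Me3SnSnMe3 (excess), Pd(PPh3)4 (5 mol%), toluene, 80 °C
Reagents that add atoms: hexamethylditin, C[Sn](C)(C)[Sn](C)(C)C
Why: Palladium-catalysed stannylation of an alkenyl iodide with a distannane (oxidative addition, Sn–Sn transmetalation, reductive elimination) proceeds with retention of alkene geometry and tolerates the ester.

Step 13
Reactants: 19 (Z)-{(5R)-3-chloro-5-[(2Z)-oct-2-en-1-yl]-2-oxo-5-(triethylsilyloxy)cyclopent-3-en-1-ylidene}methyl trifluoromethanesulfonate; 23 methyl (5Z)-6-(trimethylstannyl)hex-5-enoate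
Product: 24 methyl (5Z,7Z)-7-[(5R)-3-chloro-5-[(2Z)-oct-2-en-1-yl]-2-oxo-5-(triethylsilyloxy)cyclopent-3-en-1-ylidene]hept-5-enoate
Conditions: Pd2(dba)3 (5 mol%), AsPh3 (40 mol%), NMP, rt, dark
Reagents that add atoms: none
Why: Stille coupling: zerovalent palladium inserts into the C–OTf bond much faster than into the alkenyl C–Cl bond, the weakly donating arsine speeds up transmetalation at room temperature, and both alkene partners keep their geometry, so C6–C7 should form with 5Z and 7Z.

Step 14
Reactants: 24 methyl (5Z,7Z)-7-[(5R)-3-chloro-5-[(2Z)-oct-2-en-1-yl]-2-oxo-5-(triethylsilyloxy)cyclopent-3-en-1-ylidene]hept-5-enoate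
Product: 25 methyl (5Z,7Z)-7-[(5R)-3-chloro-5-hydroxy-5-[(2Z)-oct-2-en-1-yl]-2-oxocyclopent-3-en-1-ylidene]hept-5-enoate (chlorovulone IV)
Conditions: HF·pyridine, pyridine, THF, 0 °C, dark
Reagents that add atoms: none
Why: Fluoride-mediated cleavage of the silyl ether under pyridine buffering should free the tertiary C12 alcohol without ionising it and without isomerising the light- and acid-sensitive dienone.

**Compound list**

1 | ethyl 3-(trimethylsilyl)prop-2-ynoate | CCOC(=O)C#C[Si](C)(C)C | starting material
2 | allylmagnesium bromide | C=CC[Mg]Br | starting material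
3 | 1-(trimethylsilyl)hex-5-en-1-yn-3-one (formed in the flask) | C=CCC(=O)C#C[Si](C)(C)C | intermediate
4 | 4-[(trimethylsilyl)ethynyl]hepta-1,6-dien-4-ol | C=CCC(O)(CC=C)C#C[Si](C)(C)C | intermediate
5 | triethyl({4-[(trimethylsilyl)ethynyl]hepta-1,6-dien-4-yl}oxy)silane | C=CCC(O[Si](CC)(CC)CC)(CC=C)C#C[Si](C)(C)C | intermediate
6 | triethyl[(4-ethynylhepta-1,6-dien-4-yl)oxy]silane | C=CCC(O[Si](CC)(CC)CC)(CC=C)C#C | intermediate
7 | lithium acetylide of 6 (formed in the flask) | C=CCC(O[Si](CC)(CC)CC)(CC=C)C#C[Li] | intermediate
8 | {[4-(chloroethynyl)hepta-1,6-dien-4-yl]oxy}triethylsilane | C=CCC(O[Si](CC)(CC)CC)(CC=C)C#CCl | intermediate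
9 | bis(1,2,4-trioxolane) of 8 (formed in the flask) | ClC#CC(O[Si](CC)(CC)CC)(CC1OCOO1)CC1OCOO1 | intermediate
10 | 3-(chloroethynyl)-3-(triethylsilyloxy)pentanedial | O=CCC(O[Si](CC)(CC)CC)(CC=O)C#CCl | intermediate
11 | 2-[(1S)-3-chloro-4-oxo-1-(triethylsilyloxy)cyclopent-2-en-1-yl]acetaldehyde | O=CC[C@@]1(O[Si](CC)(CC)CC)C=C(Cl)C(=O)C1 | intermediate
12 | hexyltriphenylphosphonium bromide | CCCCCC[P+](c1ccccc1)(c1ccccc1)c1ccccc1.[Br-] | starting material
13 | hexylidenetriphenylphosphorane (formed in the flask) | CCCCCC=P(c1ccccc1)(c1ccccc1)c1ccccc1 | intermediate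
14 | (4S)-2-chloro-4-[(2Z)-oct-2-en-1-yl]-4-(triethylsilyloxy)cyclopent-2-en-1-one | CCCCC/C=C\C[C@@]1(O[Si](CC)(CC)CC)C=C(Cl)C(=O)C1 | intermediate
15 | lithium dienolate of 14, C8=C9 enolate (formed in the flask) | CCCCC/C=C\C[C@@]1(O[Si](CC)(CC)CC)C=C(Cl)C(O[Li])=C1 | intermediate
16 | lithium chelate of 17, lithium on the C7 oxygen and bridged to the C9 carbonyl (formed in the flask) | CCCCC/C=C\C[C@@]1(O[Si](CC)(CC)CC)C=C(Cl)C(=O)/C1=C\O[Li] | intermediate
17 | (4R,5Z)-2-chloro-5-(hydroxymethylidene)-4-[(2Z)-oct-2-en-1-yl]-4-(triethylsilyloxy)cyclopent-2-en-1-one | CCCCC/C=C\C[C@@]1(O[Si](CC)(CC)CC)C=C(Cl)C(=O)/C1=C\O | intermediate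
18 | sodium chelate of 17, sodium on the C7 oxygen and bridged to the C9 carbonyl (formed in the flask) | CCCCC/C=C\C[C@@]1(O[Si](CC)(CC)CC)C=C(Cl)C(=O)/C1=C\O[Na] | intermediate
19 | (Z)-{(5R)-3-chloro-5-[(2Z)-oct-2-en-1-yl]-2-oxo-5-(triethylsilyloxy)cyclopent-3-en-1-ylidene}methyl trifluoromethanesulfonate | CCCCC/C=C\C[C@@]1(O[Si](CC)(CC)CC)C=C(Cl)C(=O)/C1=C\OS(=O)(=O)C(F)(F)F | intermediate
20 | methyl hex-5-ynoate | C#CCCCC(=O)OC | starting material
21 | methyl 6-iodohex-5-ynoate | IC#CCCCC(=O)OC | intermediate
22 | methyl (5Z)-6-iodohex-5-enoate | I/C=C\CCCC(=O)OC | intermediate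
23 | methyl (5Z)-6-(trimethylstannyl)hex-5-enoate | C[Sn](C)(C)/C=C\CCCC(=O)OC | intermediate
24 | methyl (5Z,7Z)-7-[(5R)-3-chloro-5-[(2Z)-oct-2-en-1-yl]-2-oxo-5-(triethylsilyloxy)cyclopent-3-en-1-ylidene]hept-5-enoate | CCCCC/C=C\C[C@@]1(O[Si](CC)(CC)CC)C=C(Cl)C(=O)/C1=C\C=C/CCCC(=O)OC | intermediate
25 | methyl (5Z,7Z)-7-[(5R)-3-chloro-5-hydroxy-5-[(2Z)-oct-2-en-1-yl]-2-oxocyclopent-3-en-1-ylidene]hept-5-enoate (chlorovulone IV) | CCCCC/C=C\C[C@@]1(O)C=C(Cl)C(=O)/C1=C\C=C/CCCC(=O)OC | target

**Step count and risks**

Total step count: 14. Longest linear sequence: 11 steps (steps 1 to 9, 13 and 14); steps 10 to 12 make the stannane.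

Steps most likely to fail:

1. Step 6. What may go wrong: the chiral rhodium complex may not tell the two formyl arms apart, so that 11 forms with low enantiomeric purity, or it may be used up by the chloroalkyne through C–Cl oxidative addition or chlorovinylidene formation before C–H activation. The fallback uses known chemistry and takes the C12 configuration from a resolved building block by 1,3-transfer instead of from a catalyst. It sets out from allylmagnesium bromide 2, which is added in THF at −78 °C to commercial (4R)-4-(tert-butyldimethylsilyloxy)cyclopent-2-en-1-one F1. 1,2-Addition anti to the silyloxy group should give (1S,4R)-4-(tert-butyldimethylsilyloxy)-1-(prop-2-en-1-yl)cyclopent-2-en-1-ol F2; the minor syn adduct must be removed by chromatography, because it would lead to the enantiomer. Bu4NF in THF frees (1S,4R)-1-(prop-2-en-1-yl)cyclopent-2-ene-1,4-diol F3, and MnO2 in CH2Cl2 oxidises only the secondary allylic alcohol to (4S)-4-hydroxy-4-(prop-2-en-1-yl)cyclopent-2-en-1-one F4, in which the former ketone carbon has become the C12 carbinol. Because Cl2 would also attack the allyl group, chlorine is brought in through the epoxide: H2O2 and NaOH in MeOH at 0 °C give (4S)-2,3-epoxy-4-hydroxy-4-(prop-2-en-1-yl)cyclopentan-1-one F5, and HCl in THF opens it at the carbon next to the carbonyl and removes water to give (4S)-2-chloro-4-hydroxy-4-(prop-2-en-1-yl)cyclopent-2-en-1-one F6. Et3SiOTf and 2,6-lutidine give (4S)-2-chloro-4-(prop-2-en-1-yl)-4-(triethylsilyloxy)cyclopent-2-en-1-one F7. Ozonolysis of the allyl group alone (O3, CH2Cl2, −78 °C; PPh3), which the electron-poor chloroenone should survive, comes back to the route at compound 11.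

2. Step 9. What may go wrong: the sodium chelate may open before sulfonylation, or the triflate may isomerise by addition and loss of triflate, so that 7E and 7Z triflates form together; sulfonylation at the ketone oxygen is also possible. The fallback replaces the enol triflate and the coupling by the classical aldol condensation of this compound class. It sets out from cyclopentenone 14. Methyl (5Z)-7-oxohept-5-enoate F8 would be made from iodide 22 by formylation with CO and Bu3SnH under Pd(PPh3)4 catalysis (THF, 50 °C). Lithium dienolate 15 (LiN(SiMe3)2, THF, −78 °C) is added to F8 to give methyl (5Z)-7-[(5S)-3-chloro-5-[(2Z)-oct-2-en-1-yl]-2-oxo-5-(triethylsilyloxy)cyclopent-3-en-1-yl]-7-hydroxyhept-5-enoate F9 as a mixture at C7 and C8. MsCl and Et3N in CH2Cl2 at 0 °C give methyl (5Z)-7-[(5S)-3-chloro-5-[(2Z)-oct-2-en-1-yl]-2-oxo-5-(triethylsilyloxy)cyclopent-3-en-1-yl]-7-(methanesulfonyloxy)hept-5-enoate F10, which loses methanesulfonate with Et3N on warming. The dienone is expected as a mixture of the 7Z isomer and methyl (5Z,7E)-7-[(5R)-3-chloro-5-[(2Z)-oct-2-en-1-yl]-2-oxo-5-(triethylsilyloxy)cyclopent-3-en-1-ylidene]hept-5-enoate F11. Chromatography separates the 7Z isomer, and the fallback comes back to the route at compound 24. This sequence does not control the C7=C8 geometry, which is why it is the fallback and not the route.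

3. Step 13. What may go wrong: the C7=C8 geometry may leak in the oxo-alkenylpalladium intermediate when transmetalation from the Z-alkenylstannane is slow, and protodestannylation and homocoupling of 23 may then take over. The fallback sets the C5=C6 geometry by reduction after the coupling. It sets out from triflate 19 and methyl hex-5-ynoate 20. Sonogashira coupling (Pd(PPh3)4, CuI, 2,6-lutidine, DMF, 0 °C to rt), in which the copper acetylide transmetalates fast, should give methyl (7Z)-7-[(5R)-3-chloro-5-[(2Z)-oct-2-en-1-yl]-2-oxo-5-(triethylsilyloxy)cyclopent-3-en-1-ylidene]hept-5-ynoate F12. Semi-hydrogenation of the alkyne (H2, Pd/CaCO3 poisoned with Pb(OAc)2, quinoline, EtOAc, 0 °C) gives the 5Z alkene and comes back to the route at compound 24.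

**Further compounds**

F1 | step 6 | (4R)-4-(tert-butyldimethylsilyloxy)cyclopent-2-en-1-one (commercial) | O=C1C=C[C@H](O[Si](C)(C)C(C)(C)C)C1
F2 | step 6 | (1S,4R)-4-(tert-butyldimethylsilyloxy)-1-(prop-2-en-1-yl)cyclopent-2-en-1-ol | C=CC[C@@]1(O)C=C[C@H](O[Si](C)(C)C(C)(C)C)C1
F3 | step 6 | (1S,4R)-1-(prop-2-en-1-yl)cyclopent-2-ene-1,4-diol | C=CC[C@@]1(O)C=C[C@H](O)C1
F4 | step 6 | (4S)-4-hydroxy-4-(prop-2-en-1-yl)cyclopent-2-en-1-one | C=CC[C@@]1(O)C=CC(=O)C1
F5 | step 6 | (4S)-2,3-epoxy-4-hydroxy-4-(prop-2-en-1-yl)cyclopentan-1-one (epoxide face not controlled) | C=CC[C@@]1(O)C2OC2C(=O)C1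
F6 | step 6 | (4S)-2-chloro-4-hydroxy-4-(prop-2-en-1-yl)cyclopent-2-en-1-one | C=CC[C@@]1(O)C=C(Cl)C(=O)C1
F7 | step 6 | (4S)-2-chloro-4-(prop-2-en-1-yl)-4-(triethylsilyloxy)cyclopent-2-en-1-one | C=CC[C@@]1(O[Si](CC)(CC)CC)C=C(Cl)C(=O)C1
F8 | step 9 | methyl (5Z)-7-oxohept-5-enoate | COC(=O)CCC/C=C\C=O
F9 | step 9 | methyl (5Z)-7-[(5S)-3-chloro-5-[(2Z)-oct-2-en-1-yl]-2-oxo-5-(triethylsilyloxy)cyclopent-3-en-1-yl]-7-hydroxyhept-5-enoate (mixture at C7 and C8) | CCCCC/C=C\C[C@@]1(O[Si](CC)(CC)CC)C=C(Cl)C(=O)C1C(O)/C=C\CCCC(=O)OC
F10 | step 9 | methyl (5Z)-7-[(5S)-3-chloro-5-[(2Z)-oct-2-en-1-yl]-2-oxo-5-(triethylsilyloxy)cyclopent-3-en-1-yl]-7-(methanesulfonyloxy)hept-5-enoate (mixture at C7 and C8) | CCCCC/C=C\C[C@@]1(O[Si](CC)(CC)CC)C=C(Cl)C(=O)C1C(OS(C)(=O)=O)/C=C\CCCC(=O)OC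
F11 | step 9 | methyl (5Z,7E)-7-[(5R)-3-chloro-5-[(2Z)-oct-2-en-1-yl]-2-oxo-5-(triethylsilyloxy)cyclopent-3-en-1-ylidene]hept-5-enoate | CCCCC/C=C\C[C@@]1(O[Si](CC)(CC)CC)C=C(Cl)C(=O)/C1=C/C=C\CCCC(=O)OC
F12 | step 13 | methyl (7Z)-7-[(5R)-3-chloro-5-[(2Z)-oct-2-en-1-yl]-2-oxo-5-(triethylsilyloxy)cyclopent-3-en-1-ylidene]hept-5-ynoate | CCCCC/C=C\C[C@@]1(O[Si](CC)(CC)CC)C=C(Cl)C(=O)/C1=C\C#CCCCC(=O)OC
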